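The cyclohexanone ring (C1 ketone, C2–C3 epoxide, C4 methylene, C5 bearing the side chain, C6 ester carbon) is cut at C3–C4 and C5–C6, a Diels–Alder disconnection into a 2-silyloxy-3-methylbutadiene and a vinyl ketone. The C1 oxygen and C5 are 1,3-related, the reverse of what a free 2-silyloxy diene gives, so the C1 enol oxygen and the C8 carbinol oxygen of the side chain are joined in a diisopropylsilyl acetal. A type 2 intramolecular Diels–Alder reaction of this open-chain triene forms both bonds at once, enforces the regiochemistry and relays the C8 configuration to C5; the bridged silyl enol ether is then unravelled to the enone.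

Key step: step 4

Remark on numbering: ring C1 (C=O), C2 (C–CH3), C3 (CH), C4 (CH2), C5 (CH carrying the side chain), C6 (CH–O); side chain C7 (=C14H2), C8 (CH–O), C9 (CH2), C10 (CH), C11 (C(CH3)2).

Assumption: in the tethered transition state of step 4 the vinyl ketone is taken to react in its s-cis conformation. This fixes the choice of the (R)-glycidate and the inversion at C8 in step 7. Compounds 1, 2, 4, 5, 8, 9, 13, 17, 19, 21, 22 and 26 are taken as commercial.

Step 1
Reactants: 1 methyl (2R)-oxirane-2-carboxylate; 2 (2-methylprop-1-en-1-yl)magnesium bromide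
Product: 3 methyl (2R)-2-hydroxy-5-methylhex-4-enoate
Conditions: CuI (10 mol%), THF, −50 → −30 °C; aq. NH4Cl
Reagents that add atoms: (2-methylprop-1-en-1-yl)magnesium bromide, CC(C)=C[Mg]Br
Why: Copper-catalysed SN2 opening of the terminal epoxide by the alkenyl Grignard reagent should occur at the unhindered CH2 carbon and faster than ester addition at low temperature, so the chiral-pool stereocenter (future C8, R) is carried over untouched.

Step 2
Reactants: 3 methyl (2R)-2-hydroxy-5-methylhex-4-enoate; 4 N,O-dimethylhydroxylamine hydrochloride; 5 vinylmagnesium bromide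
Product: 7 (4R)-4-hydroxy-7-methylocta-1,6-dien-3-one, via Weinreb amide 6 (not isolated)
Conditions: 4, iPrMgCl, THF, −20 °C; then 5, −20 → 0 °C; inverse quench into cold 1 M HCl
Reagents that add atoms: vinylmagnesium bromide, C=C[Mg]Br
Why: One-pot Weinreb amide formation (aminolysis of the ester by the chloromagnesium amide) and Weinreb ketone synthesis: the chelated tetrahedral intermediate should prevent over-addition, the C8 magnesium alkoxide protects the stereocenter from enolisation, and the acidic inverse quench keeps the released amine from adding to the vinyl ketone.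

Step 3
Reactants: 8 3-methylbut-3-en-2-one; 9 dichlorodi(propan-2-yl)silane; 7 (4R)-4-hydroxy-7-methylocta-1,6-dien-3-one
Product: 11 [(3-methylbuta-1,3-dien-2-yl)oxy]{[(4R)-7-methyl-3-oxoocta-1,6-dien-4-yl]oxy}di(propan-2-yl)silane, via chlorosilyl dienol ether 10 (not isolated)
Conditions: LiN(iPr)2, THF, −78 °C; 9; then 7, Et3N, 4-(dimethylamino)pyridine (cat.), −78 → 0 °C
Reagents that add atoms: dichlorodi(propan-2-yl)silane, CC(C)[Si](Cl)(Cl)C(C)C
Why: Kinetic deprotonation of the methyl ketone gives the cross-conjugated lithium dienolate, whose O-silylation by the hindered dichlorosilane should stop at the monochloride 10, and the remaining Si–Cl bond is then displaced by the secondary alcohol of 7 (stepwise unsymmetrical silyl acetal formation); no stereocenter is formed.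

Step 4
Reactants: 11 [(3-methylbuta-1,3-dien-2-yl)oxy]{[(4R)-7-methyl-3-oxoocta-1,6-dien-4-yl]oxy}di(propan-2-yl)silane
Product: 12 (5R,7R)-10-methyl-5-(3-methylbut-2-en-1-yl)-3,3-di(propan-2-yl)-2,4-dioxa-3-silabicyclo[5.3.1]undec-1(10)-en-6-one (bicycle C7 = ring C5 of the target; bicycle C5 = C8 of the target)
Conditions: PhMe (0.01 M), 2,6-di-tert-butyl-4-methylphenol (cat.), 110 °C
Reagents that add atoms: none
Why: Concerted but asynchronous [4+2] cycloaddition (type 2 intramolecular Diels–Alder reaction) between the 2-silyloxy-3-methylbutadiene and the vinyl ketone held on the same silicon atom, forming C3–C4 and C5–C6 together; the closest known reaction type is the type 2 intramolecular Diels–Alder reaction of trienes joined by a disposable silyl acetal tether. It closes the cyclohexene ring (C1–C6) by suprafacial [4+2] addition and, through the new C5–C6 bond, the eight-membered 1,3-dioxa-2-sila bridge, giving a bicyclo[5.3.1] bridgehead silyl enol ether. The regiochemistry needed is the 1,3-relation of the C1 oxygen and the C5 acyl group, opposite to the 1,4-preference of a free 2-silyloxy diene; the five-atom O–Si–O–C8–C7 tether secures it, because from C1 it can only reach a dienophile carbon that bonds to the neighbouring diene terminus C6. The single new stereocenter C5 is controlled by C8: the tether holds the C7 carbonyl under the diene and turns the C8–O bond toward the diene, and in the s-cis enone the C8–H then lies in the enone plane beside C5–H while the C9 methylene points to the open face, so one face of the vinyl group is presented. This should give the bridgehead configuration shown for 12, which is the C5 configuration of the target. High dilution and the radical inhibitor suppress dimerisation and polymerisation of the vinyl ketone.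

Step 5
Reactants: 12 the cycloadduct; 13 Tebbe reagent Cp2Ti(μ-CH2)(μ-Cl)AlMe2
Product: 14 (5R,7R)-10-methyl-6-methylidene-5-(3-methylbut-2-en-1-yl)-3,3-di(propan-2-yl)-2,4-dioxa-3-silabicyclo[5.3.1]undec-1(10)-ene
Conditions: 13, pyridine, THF/PhMe, −40 → 0 °C
Reagents that add atoms: Tebbe reagent Cp2Ti(μ-CH2)(μ-Cl)AlMe2, C[Al-]1(C)C[Ti]([Cl+]1)(C1C=CC=C1)C1C=CC=C1
Why: Tebbe methylenation (titanium methylidene, via an oxatitanacyclobutane) should convert the hindered and enolisable C7 ketone into the C7=C14 alkene under non-basic conditions, so C5 and C8 are not epimerised, while the C1 carbonyl stays masked as the bridgehead silyl enol ether.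

Step 6
Reactants: 14 the methylidene bicycle
Product: 16 (5R)-5-[(3R)-3-hydroxy-6-methylhepta-1,5-dien-2-yl]-2-methylcyclohex-2-en-1-one, via silyl acetate 15 (not isolated)
Conditions: Pd(OAc)2 (1.1 equiv), MeCN, 25 °C; then HF·pyridine, THF, 0 °C
Reagents that add atoms: none
Why: Saegusa–Ito oxidation: the silyl enol ether transmetalates to a C2-bound palladium enolate, β-hydride elimination toward C3 should give the conjugated C2=C3 enone with opening of the silyl acetal, and fluoride then cleaves the residual acetoxysilyl ether on O8; no stereocenter is touched.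

Step 7
Reactants: 16 the enone alcohol; 17 angelic acid, (2Z)-2-methylbut-2-enoic acid
Product: 18 (3S)-6-methyl-2-[(1R)-4-methyl-3-oxocyclohex-3-en-1-yl]hepta-1,5-dien-3-yl (2Z)-2-methylbut-2-enoate
Conditions: PPh3, iPrO2CN=NCO2iPr (DIAD), PhMe, 0 → 25 °C
Reagents that add atoms: angelic acid, C/C=C(/C)C(=O)O
Why: Mitsunobu esterification: SN2 displacement of the alkoxyphosphonium ion of the secondary allylic alcohol by angelate should invert C8 from R to the required S while installing the first angelate.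

Step 8
Reactants: 18 the C8 angelate; 19 potassium peroxymonosulfate KHSO5 (used as Oxone, 2KHSO5·KHSO4·K2SO4)
Product: 20 (2S)-1-[(2R)-3,3-dimethyloxiran-2-yl]-3-[(1R)-4-methyl-3-oxocyclohex-3-en-1-yl]but-3-en-2-yl (2Z)-2-methylbut-2-enoate
Conditions: D-fructose-derived Shi ketone (1,2:4,5-di-O-isopropylidene-β-D-erythro-2,3-hexodiulo-2,6-pyranose, 0.3 equiv), 19, K2CO3, Bu4NHSO4, MeCN/CH2(OMe)2/aq. Na2B4O7 buffer, 0 °C
Reagents that add atoms: potassium peroxymonosulfate, [K+].[O-]S(=O)(=O)OO
Why: Shi asymmetric epoxidation: the dioxirane of the D-fructose-derived ketone should attack only the electron-rich trisubstituted C10=C11 alkene (the enone, the angelate and the ester-bearing 1,1-disubstituted alkene are electron-poorer) and set (10R) by reagent control through the spiro transition state.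

Step 9
Reactants: 20 the epoxy enone; 21 3-phenyl-2-(phenylsulfonyl)oxaziridine (Davis oxaziridine, racemic); 22 angelic anhydride, (2Z)-2-methylbut-2-enoic anhydride
Product: 24 (1S,6S)-6-{(3S)-4-[(2R)-3,3-dimethyloxiran-2-yl]-3-{[(2Z)-2-methylbut-2-enoyl]oxy}but-1-en-2-yl}-3-methyl-2-oxocyclohex-3-en-1-yl (2Z)-2-methylbut-2-enoate, via hydroxy enone 23 (not isolated)
Conditions: LiN(SiMe3)2, THF, −78 °C; 21, −78 °C; then 22, −78 → −20 °C; aq. NH4Cl
Reagents that add atoms: 3-phenyl-2-(phenylsulfonyl)oxaziridine, O=S(=O)(c1ccccc1)N1OC1c1ccccc1; angelic anhydride, C/C=C(/C)C(=O)OC(=O)/C(C)=C\C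
Why: Enolate oxidation then O-acylation: kinetic α′-deprotonation at C6 gives the cross-conjugated lithium dienolate, the Davis oxaziridine should deliver oxygen anti to the neighbouring C5 substituent (C5/C6 trans, 6S), and the lithium alkoxide formed is acylated in the same flask by the anhydride without Z to E isomerisation.

Step 10
Reactants: 24 the bis-angelate enone
Product: 25 (1S,2S,6S)-6-{(3S)-4-[(2R)-3,3-dimethyloxiran-2-yl]-3-{[(2Z)-2-methylbut-2-enoyl]oxy}but-1-en-2-yl}-2-hydroxy-3-methylcyclohex-3-en-1-yl (2Z)-2-methylbut-2-enoate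
Conditions: NaBH4, CeCl3·7H2O, MeOH, −78 °C
Reagents that add atoms: none
Why: Luche 1,2-reduction: axial hydride attack on the enone should give the pseudo-equatorial C1 alcohol, trans to the C6 ester and cis to the C5 side chain (the carvone to cis-carveol pattern), leaving esters and epoxide intact.

Step 11
Reactants: 25 the allylic alcohol; 26 tert-butyl hydroperoxide
Product: 27 (1R,2R,3S,4S,6S)-4-{(3S)-4-[(2R)-3,3-dimethyloxiran-2-yl]-3-{[(2Z)-2-methylbut-2-enoyl]oxy}but-1-en-2-yl}-2-hydroxy-1-methyl-7-oxabicyclo[4.1.0]heptan-3-yl (2Z)-2-methylbut-2-enoate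
Conditions: VO(acac)2 (5 mol%), 26, CH2Cl2, 0 → 25 °C
Reagents that add atoms: tert-butyl hydroperoxide, CC(C)(C)OO
Why: Hydroxyl-directed epoxidation of the cyclic allylic alcohol: the vanadium-bound peroxide should be delivered to C2=C3 syn to the C1 hydroxyl, that is on the face of the C5 side chain, which sets C2 and C3; the non-allylic alkenes are not touched.

Step 12
Reactants: 27 the epoxy alcohol
Product: 28 (1S,3S,4S,6S)-4-{(3S)-4-[(2R)-3,3-dimethyloxiran-2-yl]-3-{[(2Z)-2-methylbut-2-enoyl]oxy}but-1-en-2-yl}-1-methyl-2-oxo-7-oxabicyclo[4.1.0]heptan-3-yl (2Z)-2-methylbut-2-enoate (target, CNP0247177.2)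
Conditions: Dess–Martin periodinane, pyridine, CH2Cl2, 0 → 25 °C
Reagents that add atoms: none
Why: Dess–Martin oxidation of the secondary epoxy alcohol to the α,β-epoxy ketone under buffered neutral conditions should leave the C6 stereocenter, both epoxides and both angelates unchanged.

Compound list
1 | methyl (2R)-oxirane-2-carboxylate | COC(=O)[C@H]1CO1 | starting material
2 | (2-methylprop-1-en-1-yl)magnesium bromide | CC(C)=C[Mg]Br | starting material
3 | methyl (2R)-2-hydroxy-5-methylhex-4-enoate | COC(=O)[C@H](O)CC=C(C)C | intermediate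
4 | N,O-dimethylhydroxylamine hydrochloride | CNOC.Cl | starting material
5 | vinylmagnesium bromide | C=C[Mg]Br | starting material
6 | (2R)-2-hydroxy-N-methoxy-N,5-dimethylhex-4-enamide (formed in the flask) | CON(C)C(=O)[C@H](O)CC=C(C)C | intermediate
7 | (4R)-4-hydroxy-7-methylocta-1,6-dien-3-one | C=CC(=O)[C@H](O)CC=C(C)C | intermediate
8 | 3-methylbut-3-en-2-one | CC(=O)C(C)=C | starting material
9 | dichlorodi(propan-2-yl)silane | CC(C)[Si](Cl)(Cl)C(C)C | starting material
10 | chloro[(3-methylbuta-1,3-dien-2-yl)oxy]di(propan-2-yl)silane (formed in the flask) | C=C(C)C(=C)O[Si](Cl)(C(C)C)C(C)C | intermediate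
11 | [(3-methylbuta-1,3-dien-2-yl)oxy]{[(4R)-7-methyl-3-oxoocta-1,6-dien-4-yl]oxy}di(propan-2-yl)silane | C=C(C)C(=C)O[Si](C(C)C)(C(C)C)O[C@H](CC=C(C)C)C(=O)C=C | intermediate
12 | (5R,7R)-10-methyl-5-(3-methylbut-2-en-1-yl)-3,3-di(propan-2-yl)-2,4-dioxa-3-silabicyclo[5.3.1]undec-1(10)-en-6-one | O=C1[C@@H](CC=C(C)C)O[Si](C(C)C)(C(C)C)OC2=C(C)CC[C@@H]1C2 | intermediate
13 | Tebbe reagent Cp2Ti(μ-CH2)(μ-Cl)AlMe2 | C[Al-]1(C)C[Ti]([Cl+]1)(C1C=CC=C1)C1C=CC=C1 | starting material
14 | (5R,7R)-10-methyl-6-methylidene-5-(3-methylbut-2-en-1-yl)-3,3-di(propan-2-yl)-2,4-dioxa-3-silabicyclo[5.3.1]undec-1(10)-ene | C=C1[C@@H](CC=C(C)C)O[Si](C(C)C)(C(C)C)OC2=C(C)CC[C@@H]1C2 | intermediate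
15 | acetoxy{[(3R)-6-methyl-2-[(1R)-4-methyl-3-oxocyclohex-3-en-1-yl]hepta-1,5-dien-3-yl]oxy}di(propan-2-yl)silane (formed in the flask) | C=C([C@@H](CC=C(C)C)O[Si](OC(C)=O)(C(C)C)C(C)C)[C@@H]1CC=C(C)C(=O)C1 | intermediate
16 | (5R)-5-[(3R)-3-hydroxy-6-methylhepta-1,5-dien-2-yl]-2-methylcyclohex-2-en-1-one | C=C([C@@H](CC=C(C)C)O)[C@@H]1CC=C(C)C(=O)C1 | intermediate
17 | angelic acid, (2Z)-2-methylbut-2-enoic acid | C/C=C(/C)C(=O)O | starting material
18 | (3S)-6-methyl-2-[(1R)-4-methyl-3-oxocyclohex-3-en-1-yl]hepta-1,5-dien-3-yl (2Z)-2-methylbut-2-enoate | C=C([C@H](CC=C(C)C)OC(=O)/C(C)=C\C)[C@@H]1CC=C(C)C(=O)C1 | intermediate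
19 | potassium peroxymonosulfate KHSO5 (as Oxone) | [K+].[O-]S(=O)(=O)OO | starting material
20 | (2S)-1-[(2R)-3,3-dimethyloxiran-2-yl]-3-[(1R)-4-methyl-3-oxocyclohex-3-en-1-yl]but-3-en-2-yl (2Z)-2-methylbut-2-enoate | C=C([C@H](C[C@H]1OC1(C)C)OC(=O)/C(C)=C\C)[C@@H]1CC=C(C)C(=O)C1 | intermediate
21 | 3-phenyl-2-(phenylsulfonyl)oxaziridine | O=S(=O)(c1ccccc1)N1OC1c1ccccc1 | starting material
22 | angelic anhydride, (2Z)-2-methylbut-2-enoic anhydride | C/C=C(/C)C(=O)OC(=O)/C(C)=C\C | starting material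
23 | (2S)-1-[(2R)-3,3-dimethyloxiran-2-yl]-3-[(1S,2S)-2-hydroxy-4-methyl-3-oxocyclohex-3-en-1-yl]but-3-en-2-yl (2Z)-2-methylbut-2-enoate (formed in the flask as its lithium alkoxide) | C=C([C@H](C[C@H]1OC1(C)C)OC(=O)/C(C)=C\C)[C@@H]1CC=C(C)C(=O)[C@H]1O | intermediate
24 | (1S,6S)-6-{(3S)-4-[(2R)-3,3-dimethyloxiran-2-yl]-3-{[(2Z)-2-methylbut-2-enoyl]oxy}but-1-en-2-yl}-3-methyl-2-oxocyclohex-3-en-1-yl (2Z)-2-methylbut-2-enoate | C=C([C@H](C[C@H]1OC1(C)C)OC(=O)/C(C)=C\C)[C@@H]1CC=C(C)C(=O)[C@H]1OC(=O)/C(C)=C\C | intermediate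
25 | (1S,2S,6S)-6-{(3S)-4-[(2R)-3,3-dimethyloxiran-2-yl]-3-{[(2Z)-2-methylbut-2-enoyl]oxy}but-1-en-2-yl}-2-hydroxy-3-methylcyclohex-3-en-1-yl (2Z)-2-methylbut-2-enoate | C=C([C@H](C[C@H]1OC1(C)C)OC(=O)/C(C)=C\C)[C@@H]1CC=C(C)[C@H](O)[C@H]1OC(=O)/C(C)=C\C | intermediate
26 | tert-butyl hydroperoxide | CC(C)(C)OO | starting material
27 | (1R,2R,3S,4S,6S)-4-{(3S)-4-[(2R)-3,3-dimethyloxiran-2-yl]-3-{[(2Z)-2-methylbut-2-enoyl]oxy}but-1-en-2-yl}-2-hydroxy-1-methyl-7-oxabicyclo[4.1.0]heptan-3-yl (2Z)-2-methylbut-2-enoate | C=C([C@H](C[C@H]1OC1(C)C)OC(=O)/C(C)=C\C)[C@@H]1C[C@@H]2O[C@]2(C)[C@H](O)[C@H]1OC(=O)/C(C)=C\C | intermediate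
28 | (1S,3S,4S,6S)-4-{(3S)-4-[(2R)-3,3-dimethyloxiran-2-yl]-3-{[(2Z)-2-methylbut-2-enoyl]oxy}but-1-en-2-yl}-1-methyl-2-oxo-7-oxabicyclo[4.1.0]heptan-3-yl (2Z)-2-methylbut-2-enoate | C=C([C@H](C[C@H]1OC1(C)C)OC(=O)/C(C)=C\C)[C@@H]1C[C@@H]2O[C@]2(C)C(=O)[C@H]1OC(=O)/C(C)=C\C | target

Total step count: 12. Longest linear sequence: 12 steps (from 1 to 28).

Steps most likely to fail

Step 4 (key step). The facial discrimination relayed from C8 may be reversed or weak if the vinyl ketone reacts through its s-trans conformer, so that the wrong C5 epimer relative to C8 forms; intermolecular dimerisation is the second risk. The fallback inverts the stereochemical plan: it uses the enantiomeric carbinol, for which that alternative geometry gives the needed C5 configuration, and esterifies C8 with retention. It sets out from 2, which is opened onto methyl (2S)-oxirane-2-carboxylate F1 (CuI) to give methyl (2S)-2-hydroxy-5-methylhex-4-enoate F2. The procedure of step 2 converts F2 through the (2S)-Weinreb amide F3 into (4S)-4-hydroxy-7-methylocta-1,6-dien-3-one F4. F4 is joined with 8 and 9 (through 10) to the (4S)-configured silyl acetal triene F5, which is heated to the (5S,7R)-cycloadduct F6. Tebbe methylenation gives the (5S,7R)-methylidene bicycle F7, and Pd(OAc)2 then HF·pyridine give, through the (3S)-silyl acetate F8, (5R)-5-[(3S)-3-hydroxy-6-methylhepta-1,5-dien-2-yl]-2-methylcyclohex-2-en-1-one F9. F9 is esterified with retention by 17 (2,4,6-trichlorobenzoyl chloride, Et3N, 4-(dimethylamino)pyridine, PhMe) and the route is rejoined at 18.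

Step 7. The Mitsunobu reaction may suffer SN2′ attack of angelate at C14, Z to E isomerisation of the angelate by the phosphine, or poor conversion with the weakly acidic angelic acid. The fallback separates inversion from angeloylation. It sets out from 16, which is inverted under Mitsunobu conditions with 4-nitrobenzoic acid to (3S)-6-methyl-2-[(1R)-4-methyl-3-oxocyclohex-3-en-1-yl]hepta-1,5-dien-3-yl 4-nitrobenzoate F10. Methanolysis (K2CO3, MeOH) gives the (3S)-alcohol, which is the compound F9 already described, and mixed-anhydride esterification with 17 (2,4,6-trichlorobenzoyl chloride, Et3N, 4-(dimethylamino)pyridine) with retention returns to 18.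

Step 9. The one-flask hydroxylation and acylation may fail through low facial selectivity at C6, attack of the lithium enolate on the C10–C11 epoxide, the C8 ester or the sulfonimine by-product, or incomplete acylation of the hindered alkoxide. The fallback is a Rubottom oxidation with separate esterification. It sets out from 20, which is converted (LiN(SiMe3)2, Me3SiCl, THF, −78 °C) into the cross-conjugated trimethylsilyl dienol ether F11. Epoxidation with dimethyldioxirane (acetone, −78 °C) and silyl migration give the C6 trimethylsilyloxy enone F12, which is desilylated (citric acid, MeOH) to 23, isolated here. Esterification of 23 with 17 (2,4,6-trichlorobenzoyl chloride, Et3N, 4-(dimethylamino)pyridine, PhMe) returns to 24.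

Further compounds
F1 | step 4 | methyl (2S)-oxirane-2-carboxylate | COC(=O)[C@@H]1CO1
F2 | step 4 | methyl (2S)-2-hydroxy-5-methylhex-4-enoate | COC(=O)[C@@H](O)CC=C(C)C
F3 | step 4 | (2S)-2-hydroxy-N-methoxy-N,5-dimethylhex-4-enamide | CON(C)C(=O)[C@@H](O)CC=C(C)C
F4 | step 4 | (4S)-4-hydroxy-7-methylocta-1,6-dien-3-one | C=CC(=O)[C@@H](O)CC=C(C)C
F5 | step 4 | [(3-methylbuta-1,3-dien-2-yl)oxy]{[(4S)-7-methyl-3-oxoocta-1,6-dien-4-yl]oxy}di(propan-2-yl)silane | C=C(C)C(=C)O[Si](C(C)C)(C(C)C)O[C@@H](CC=C(C)C)C(=O)C=C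
F6 | step 4 | (5S,7R)-10-methyl-5-(3-methylbut-2-en-1-yl)-3,3-di(propan-2-yl)-2,4-dioxa-3-silabicyclo[5.3.1]undec-1(10)-en-6-one | O=C1[C@H](CC=C(C)C)O[Si](C(C)C)(C(C)C)OC2=C(C)CC[C@@H]1C2
F7 | step 4 | (5S,7R)-10-methyl-6-methylidene-5-(3-methylbut-2-en-1-yl)-3,3-di(propan-2-yl)-2,4-dioxa-3-silabicyclo[5.3.1]undec-1(10)-ene | C=C1[C@H](CC=C(C)C)O[Si](C(C)C)(C(C)C)OC2=C(C)CC[C@@H]1C2
F8 | step 4 | acetoxy{[(3S)-6-methyl-2-[(1R)-4-methyl-3-oxocyclohex-3-en-1-yl]hepta-1,5-dien-3-yl]oxy}di(propan-2-yl)silane | C=C([C@H](CC=C(C)C)O[Si](OC(C)=O)(C(C)C)C(C)C)[C@@H]1CC=C(C)C(=O)C1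
F9 | step 4 | (5R)-5-[(3S)-3-hydroxy-6-methylhepta-1,5-dien-2-yl]-2-methylcyclohex-2-en-1-one | C=C([C@H](CC=C(C)C)O)[C@@H]1CC=C(C)C(=O)C1
F10 | step 7 | (3S)-6-methyl-2-[(1R)-4-methyl-3-oxocyclohex-3-en-1-yl]hepta-1,5-dien-3-yl 4-nitrobenzoate | C=C([C@H](CC=C(C)C)OC(=O)c1ccc(cc1)[N+](=O)[O-])[C@@H]1CC=C(C)C(=O)C1
F11 | step 9 | (2S)-1-[(2R)-3,3-dimethyloxiran-2-yl]-3-[(1R)-4-methyl-3-(trimethylsilyloxy)cyclohexa-2,4-dien-1-yl]but-3-en-2-yl (2Z)-2-methylbut-2-enoate | C=C([C@H](C[C@H]1OC1(C)C)OC(=O)/C(C)=C\C)[C@@H]1CC=C(C)C(O[Si](C)(C)C)=C1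
F12 | step 9 | (2S)-1-[(2R)-3,3-dimethyloxiran-2-yl]-3-[(1S,2S)-4-methyl-3-oxo-2-(trimethylsilyloxy)cyclohex-3-en-1-yl]but-3-en-2-yl (2Z)-2-methylbut-2-enoate | C=C([C@H](C[C@H]1OC1(C)C)OC(=O)/C(C)=C\C)[C@@H]1CC=C(C)C(=O)[C@H]1O[Si](C)(C)C
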